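Everything rests on cutting ring C of the flavanone half into the heterodiene O1–C8a=C4a–C4, anchored in ring A, and the C2–C3 unit of 4-vinylanisole. One inverse-demand hetero-[4+2] addition under a chiral Brønsted acid forms O1–C2 and C3–C4, closes the pyran and sets C2. The feature exploited is that C2 bears both O1 and the cation-stabilising anisyl group, which matches the polarity of the styrene. The precursor is a salicylaldehyde with one free phenol whose C5 carries the benzyl-protected flavone half. A bromine at its C3 (later C8) directs the halogenations, blocks ring A and leaves in the final hydrogenolysis. C4 arrives as a methyl ether.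

Key step: step 9

Remark on numbering: the carbon that bears the flavone half is C5 of the salicylaldehyde (para to the free hydroxyl) and becomes C6 of the flavan.
Remark on the catalyst: the sense of induction cannot be predicted with certainty, so the enantiomer of the acid that leads into the 2S series is chosen by trial.
Assumption on the axis: the biaryl bond has only three small oxygen ortho substituents and is treated as freely rotating, in line with a target SMILES without an axial descriptor.

Step 1
Reactants: 1 2',4',6'-trihydroxyacetophenone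
Product: 2 4',6'-bis(benzyloxy)-2'-hydroxyacetophenone
Conditions: BnBr (2.1 equiv), K2CO3 (2.2 equiv), DMF, rt to 50 °C
Reagents that add atoms: benzyl bromide, BrCc1ccccc1
Why: The Williamson ether synthesis should stop after two benzylations because the last hydroxyl is held in a strong hydrogen bond to the acetyl oxygen and is much less nucleophilic.

Step 2
Reactants: 2 4',6'-bis(benzyloxy)-2'-hydroxyacetophenone; 3 3-iodo-4-methoxybenzaldehyde
Product: 4 (E)-1-[2,4-bis(benzyloxy)-6-hydroxyphenyl]-3-(3-iodo-4-methoxyphenyl)prop-2-en-1-one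
Conditions: KOH, EtOH/THF, rt
Reagents that add atoms: none
Why: Claisen–Schmidt condensation of a methyl ketone with a non-enolisable aldehyde gives the E-enone by E1cB loss of water, and the aryl iodide is inert to hydroxide at room temperature.

Step 3
Reactants: 4 (E)-chalcone
Product: 5 5,7-bis(benzyloxy)-3'-iodo-4'-methoxyflavone
Conditions: I2 (10 mol %), DMSO, 120 °C, short heating
Reagents that add atoms: none
Why: Iodine/DMSO oxidative cyclisation of a 2'-hydroxychalcone (oxa-Michael closure, then iodination and loss of HI, with DMSO as terminal oxidant) is the standard entry to flavones and should spare the aryl iodide and the benzyl ethers.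

Step 4
Reactants: 5 5,7-bis(benzyloxy)-3'-iodo-4'-methoxyflavone
Product: 6 5,7-bis(benzyloxy)-4'-methoxyflavone-3'-boronic acid pinacol ester
Conditions: B2pin2, Pd(dppf)Cl2 (5 mol %), KOAc, 1,4-dioxane, 90 °C
Reagents that add atoms: bis(pinacolato)diboron, CC1(C)OB(OC1(C)C)B1OC(C)(C)C(C)(C)O1
Why: Miyaura borylation puts boron on the ring where it has only one ortho methoxy group, which gives a boronate far less prone to protodeboronation than a 2,6-dialkoxyarylboron reagent made from ring A.

Step 5
Reactants: 7 3,5-bis(benzyloxy)phenol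
Product: 8 4,6-bis(benzyloxy)salicylaldehyde (2,4-bis(benzyloxy)-6-hydroxybenzaldehyde)
Conditions: MgCl2 (anhydrous), Et3N, (CH2O)n, MeCN, reflux
Reagents that add atoms: paraformaldehyde (as formaldehyde), C=O
Why: The magnesium-mediated ortho-formylation (Casnati–Skattebøl reaction) delivers formaldehyde only next to the magnesium-bound phenol oxygen, and the two ortho carbons of the symmetric phenol are equivalent, so a single aldehyde should result.

Step 6
Reactants: 8 4,6-bis(benzyloxy)salicylaldehyde
Product: 9 3-bromo-4,6-bis(benzyloxy)salicylaldehyde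
Conditions: NBS (1.0 equiv), CH2Cl2, –10 °C, dark
Reagents that add atoms: N-bromosuccinimide, O=C1CCC(=O)N1Br
Why: Electrophilic aromatic bromination should take C3, ortho to the chelated hydroxyl and para to the 6-benzyloxy group, as is usual for 2-hydroxy-4,6-dialkoxyaryl carbonyl compounds, because C5 is screened by two benzyloxy groups.

Step 7
Reactants: 9 3-bromo-4,6-bis(benzyloxy)salicylaldehyde
Product: 10 3-bromo-5-iodo-4,6-bis(benzyloxy)salicylaldehyde
Conditions: NIS (1.1 equiv), TFA (cat.), MeCN, rt
Reagents that add atoms: N-iodosuccinimide, O=C1CCC(=O)N1I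
Why: Acid-activated electrophilic iodination can only take the last free ring carbon, C5 between the benzyloxy groups, which avoids lithiating benzyl ethers that are prone to benzylic deprotonation and Wittig rearrangement.

Step 8
Reactants: 10 3-bromo-5-iodo-4,6-bis(benzyloxy)salicylaldehyde; 6 flavone 3'-boronic acid pinacol ester
Product: 11 3-bromo-4,6-bis(benzyloxy)-5-[5-(5,7-bis(benzyloxy)-4-oxo-4H-chromen-2-yl)-2-methoxyphenyl]salicylaldehyde
Conditions: Pd(OAc)2 (5 mol %), SPhos (10 mol %), K3PO4, toluene/H2O, 70 °C, 6 as limiting reagent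
Reagents that add atoms: none
Why: In this Suzuki–Miyaura coupling zerovalent palladium inserts into C–I much faster than into C–Br, and the bulky electron-rich biarylphosphine is suited to tri-ortho-substituted biaryls.

Step 9
Reactants: 11 biaryl salicylaldehyde; 12 4-vinylanisole (3 equiv)
Product: 15 (2S,4S)-5,7-bis(benzyloxy)-8-bromo-4-methoxy-2-(4-methoxyphenyl)-6-[5-(5,7-bis(benzyloxy)-4-oxo-4H-chromen-2-yl)-2-methoxyphenyl]chroman (2,4-cis), via dimethyl acetal 13 (not isolated), via methoxy quinone methide 14 (not isolated)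
Conditions: HC(OMe)3 (2 equiv), TRIP [3,3'-bis(2,4,6-triisopropylphenyl)-1,1'-binaphthyl-2,2'-diyl hydrogen phosphate] (10 mol %, the enantiomer that gives 2S), 5 Å MS, toluene, 0 °C
Reagents that add atoms: trimethyl orthoformate, COC(OC)OC
Why: Proposed new method: the acid and HC(OMe)3 turn the aldehyde into acetal 13, loss of methanol gives quinone methide 14 (O-protonated form: the aryl oxocarbenium ion) hydrogen-bonded through O1 to the chiral phosphate, and the CH2 terminus of 12 attacks C4 while the anisyl-stabilised carbon bonds to O1 in a concerted but asynchronous inverse-demand hetero-[4+2] addition that re-aromatises ring A. The closest known reaction types are achiral acid-promoted additions of styrenes to quinone methides made from salicylaldehydes and orthoformates, which give 4-alkoxyflavans, and chiral phosphoric acid catalysed cycloadditions of quinone methides made from 2-hydroxybenzyl alcohols; the enantioselective merger with a plain styrene is not established. Ring C closes as a six-membered pyran in the cycloaddition itself, O1–C2 and C3–C4 forming in one event, so no separate ring-closure mode competes. C2 is controlled by the catalyst, whose 3,3'-aryl groups leave one face of the bound heterodiene open to the styrene, and C4 follows from the endo placement of the anisyl group (2,4-cis); as C4 is flattened in step 11, its epimer is equally useful. The step needs regioselectivity, secured by the polarity match between the 4-methoxy-activated alkene and the C4-electrophilic heterodiene, and site selectivity, secured by the single free phenol, which places the aryl substituent at C6. The C8 bromine closes the only nucleophilic ring A carbon to Friedel–Crafts attack by C4 cations and makes 14 more electrophilic, and a phosphoric acid is too weak to polymerise 12 quickly at 0 °C.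

Step 10
Reactants: 15 (2S,4S)-8-bromo-4-methoxyflavan
Product: 16 (2S)-5,7-bis(benzyloxy)-8-bromo-2-(4-methoxyphenyl)-6-[5-(5,7-bis(benzyloxy)-4-oxo-4H-chromen-2-yl)-2-methoxyphenyl]chroman-4-ol (both C4 epimers)
Conditions: p-TsOH·H2O (10 mol %), THF/H2O (4:1), rt
Reagents that add atoms: water, O
Why: SN1 solvolysis of the benzylic methyl ether needs only weak acid because the C4 cation is stabilised by O1 and the 5- and 7-benzyloxy groups, while O1–C2 stays intact and blocked C8 rules out self-condensation, so C2 should be retained.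

Step 11
Reactants: 16 (2S)-flavan-4-ol
Product: 17 (2S)-5,7-bis(benzyloxy)-8-bromo-2-(4-methoxyphenyl)-6-[5-(5,7-bis(benzyloxy)-4-oxo-4H-chromen-2-yl)-2-methoxyphenyl]chroman-4-one
Conditions: Dess–Martin periodinane, pyridine, CH2Cl2, 0 °C to rt
Reagents that add atoms: none
Why: Dess–Martin oxidation converts both C4 epimers of the secondary benzylic alcohol into one ketone under buffered conditions, and with all phenols protected no retro-oxa-Michael opening should threaten C2.

Step 12
Reactants: 17 (2S)-8-bromo tetrabenzyl flavanone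
Product: 18 (2S)-5,7-dihydroxy-6-[5-(5,7-dihydroxy-4-oxo-4H-chromen-2-yl)-2-methoxyphenyl]-2-(4-methoxyphenyl)chroman-4-one (CNP0081547.1)
Conditions: H2 (1 atm), Pd/C (10 wt %), NaOAc (1.1 equiv), THF/MeOH, rt
Reagents that add atoms: none
Why: Catalytic hydrogenolysis cleaves the four O-benzyl bonds and the C8–Br bond in one operation in an acetate buffer, where the flavone C2=C3 bond, the chelated ketone and the base-labile C2 centre should persist.

Compound list
1 | 2',4',6'-trihydroxyacetophenone | CC(=O)c1c(O)cc(O)cc1O | starting material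
2 | 4',6'-bis(benzyloxy)-2'-hydroxyacetophenone | CC(=O)c1c(O)cc(OCc2ccccc2)cc1OCc1ccccc1 | intermediate
3 | 3-iodo-4-methoxybenzaldehyde | COc1ccc(C=O)cc1I | starting material
4 | (E)-1-[2,4-bis(benzyloxy)-6-hydroxyphenyl]-3-(3-iodo-4-methoxyphenyl)prop-2-en-1-one | COc1ccc(/C=C/C(=O)c2c(O)cc(OCc3ccccc3)cc2OCc2ccccc2)cc1I | intermediate
5 | 5,7-bis(benzyloxy)-3'-iodo-4'-methoxyflavone | COc1ccc(-c2cc(=O)c3c(OCc4ccccc4)cc(OCc4ccccc4)cc3o2)cc1I | intermediate
6 | 5,7-bis(benzyloxy)-4'-methoxyflavone-3'-boronic acid pinacol ester | COc1ccc(-c2cc(=O)c3c(OCc4ccccc4)cc(OCc4ccccc4)cc3o2)cc1B1OC(C)(C)C(C)(C)O1 | intermediate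
7 | 3,5-bis(benzyloxy)phenol | Oc1cc(OCc2ccccc2)cc(OCc2ccccc2)c1 | starting material
8 | 4,6-bis(benzyloxy)salicylaldehyde | O=Cc1c(O)cc(OCc2ccccc2)cc1OCc1ccccc1 | intermediate
9 | 3-bromo-4,6-bis(benzyloxy)salicylaldehyde | O=Cc1c(O)c(Br)c(OCc2ccccc2)cc1OCc1ccccc1 | intermediate
10 | 3-bromo-5-iodo-4,6-bis(benzyloxy)salicylaldehyde | O=Cc1c(O)c(Br)c(OCc2ccccc2)c(I)c1OCc1ccccc1 | intermediate
11 | 3-bromo-4,6-bis(benzyloxy)-5-[5-(5,7-bis(benzyloxy)-4-oxo-4H-chromen-2-yl)-2-methoxyphenyl]salicylaldehyde | O=Cc1c(O)c(Br)c(OCc2ccccc2)c(-c2cc(-c3cc(=O)c4c(OCc5ccccc5)cc(OCc5ccccc5)cc4o3)ccc2OC)c1OCc1ccccc1 | intermediate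
12 | 4-vinylanisole | C=Cc1ccc(OC)cc1 | starting material
13 | dimethyl acetal of 11 | COC(OC)c1c(O)c(Br)c(OCc2ccccc2)c(-c2cc(-c3cc(=O)c4c(OCc5ccccc5)cc(OCc5ccccc5)cc4o3)ccc2OC)c1OCc1ccccc1 | intermediate
14 | 6-(methoxymethylidene)cyclohexa-2,4-dien-1-one derived from 13 (methoxy ortho-quinone methide) | COC=C1C(=O)C(Br)=C(OCc2ccccc2)C(-c2cc(-c3cc(=O)c4c(OCc5ccccc5)cc(OCc5ccccc5)cc4o3)ccc2OC)=C1OCc1ccccc1 | intermediate
15 | (2S,4S)-8-bromo-4-methoxyflavan, tetrabenzyl ether (2,4-cis) | COc1ccc([C@@H]2C[C@H](OC)c3c(c(Br)c(OCc4ccccc4)c(-c4cc(-c5cc(=O)c6c(OCc7ccccc7)cc(OCc7ccccc7)cc6o5)ccc4OC)c3OCc3ccccc3)O2)cc1 | intermediate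
16 | (2S)-8-bromoflavan-4-ol, tetrabenzyl ether (both C4 epimers) | COc1ccc([C@@H]2CC(O)c3c(c(Br)c(OCc4ccccc4)c(-c4cc(-c5cc(=O)c6c(OCc7ccccc7)cc(OCc7ccccc7)cc6o5)ccc4OC)c3OCc3ccccc3)O2)cc1 | intermediate
17 | (2S)-8-bromoflavanone, tetrabenzyl ether | COc1ccc([C@@H]2CC(=O)c3c(c(Br)c(OCc4ccccc4)c(-c4cc(-c5cc(=O)c6c(OCc7ccccc7)cc(OCc7ccccc7)cc6o5)ccc4OC)c3OCc3ccccc3)O2)cc1 | intermediate
18 | CNP0081547.1, (2S)-flavanone–flavone dimer | COc1ccc([C@@H]2CC(=O)c3c(cc(O)c(-c4cc(-c5cc(=O)c6c(O)cc(O)cc6o5)ccc4OC)c3O)O2)cc1 | target

Total step count: 12. Longest linear sequence: 9 steps (1, 2, 3, 4, 8, 9, 10, 11, 12).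

Steps most likely to fail

Step 9. The donor-rich heterodiene may react too slowly with the styrene. The basic flavone carbonyl may tie up the acid, the styrene may oligomerise cationically, or facial selectivity at C2 may be poor.
- The fallback uses known chemistry only, sets out from 2, uses 6 and comes back at 17.
- Ketone 2 is brominated with NBS to 3'-bromo-4',6'-bis(benzyloxy)-2'-hydroxyacetophenone F1.
- NIS/TFA then gives 3'-bromo-5'-iodo-4',6'-bis(benzyloxy)-2'-hydroxyacetophenone F2.
- Suzuki–Miyaura coupling with 6, as in step 8, gives the biaryl acetophenone F3.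
- DMF dimethyl acetal in hot toluene gives the enaminone F4, which closes with aqueous HCl to the 2,3-unsubstituted 8-bromochromone F5.
- A rhodium-catalysed asymmetric conjugate addition (Hayashi–Miyaura reaction) then sets C2 and gives 17. It uses 4-methoxyphenylboronic acid, [Rh(OH)(cod)]2 and an electron-poor MeO-BIPHEP-type bisphosphine in toluene/H2O at rt, with the ligand enantiomer chosen for 2S.
- The flavone ring is substituted at its β-carbon and should not accept the aryl group.

Step 8. Insertion into the crowded C–I bond of the electron-rich phenoxide may be slow, so that protodeboronation and hydrodeiodination take over. Discrimination between iodine and bromine may also be lost.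
- The fallback removes the phenoxide from the coupling by changing the substrate. It sets out from 10 and comes back at 11.
- MOMCl and iPr2NEt give the methoxymethyl ether of the dihalosalicylaldehyde F6.
- Coupling of this neutral iodide with 6 gives the methoxymethyl-protected biaryl aldehyde F7.
- Dilute HCl in THF removes the acetal, which is labile next to the aldehyde, and gives 11.

Step 10. The C4 cation may lose a C3 proton and drift into flav-3-ene chemistry. Reversible opening of O1–C2 in the cation may also erode the configuration at C2.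
- The fallback replaces solvolysis by oxidation. It sets out from 15 and comes back at 17, bypassing 16.
- DDQ in CH2Cl2/pH 7 buffer abstracts hydride from C4–H of the electron-rich benzylic methyl ether, and water collapses the resulting oxocarbenium ion to the ketone with loss of methanol.
- No new isolable compound arises on this path.

Further compounds
F1 | step 9 | 3'-bromo-4',6'-bis(benzyloxy)-2'-hydroxyacetophenone | CC(=O)c1c(O)c(Br)c(OCc2ccccc2)cc1OCc1ccccc1
F2 | step 9 | 3'-bromo-5'-iodo-4',6'-bis(benzyloxy)-2'-hydroxyacetophenone | CC(=O)c1c(O)c(Br)c(OCc2ccccc2)c(I)c1OCc1ccccc1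
F3 | step 9 | biaryl acetophenone (acetyl analogue of 11) | CC(=O)c1c(O)c(Br)c(OCc2ccccc2)c(-c2cc(-c3cc(=O)c4c(OCc5ccccc5)cc(OCc5ccccc5)cc4o3)ccc2OC)c1OCc1ccccc1
F4 | step 9 | (E)-3-(dimethylamino)prop-2-en-1-one (enaminone) of F3 | CN(C)/C=C/C(=O)c1c(O)c(Br)c(OCc2ccccc2)c(-c2cc(-c3cc(=O)c4c(OCc5ccccc5)cc(OCc5ccccc5)cc4o3)ccc2OC)c1OCc1ccccc1
F5 | step 9 | 5,7-bis(benzyloxy)-8-bromo-6-[5-(5,7-bis(benzyloxy)-4-oxo-4H-chromen-2-yl)-2-methoxyphenyl]chromone | O=c1ccoc2c(Br)c(OCc3ccccc3)c(-c3cc(-c4cc(=O)c5c(OCc6ccccc6)cc(OCc6ccccc6)cc5o4)ccc3OC)c(OCc3ccccc3)c12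
F6 | step 8 | 2,4-bis(benzyloxy)-5-bromo-3-iodo-6-(methoxymethoxy)benzaldehyde | O=Cc1c(OCOC)c(Br)c(OCc2ccccc2)c(I)c1OCc1ccccc1
F7 | step 8 | methoxymethyl ether of 11 | O=Cc1c(OCOC)c(Br)c(OCc2ccccc2)c(-c2cc(-c3cc(=O)c4c(OCc5ccccc5)cc(OCc5ccccc5)cc4o3)ccc2OC)c1OCc1ccccc1
F0 | step 10 | none | none
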